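**Strategy**

Everything rests on taking apart the benzene ring of the isoquinoline (C4a, C5, C6, C7, C8, C8a). Its substitution (naphthyl at C5, OMe at C6, H at C7, OH at C8) is exactly what an aryl(alkenyl)ketene and methoxyacetylene assemble, and what is left of the heterocycle, a trans-2,6-dimethylpiperidine, has a twofold axis, so the ketone from which the alkene is made enolizes to one product only. A single photochemical operation (Wolff rearrangement, [2+2], 4π opening, 6π closure) forms C4a–C5, C5–C6, C7–C8 and C8–C8a and the aromatic ring, with C1 and C3 already set. The precursor is an N-Boc (2R,6R)-2,6-dimethyl-3,6-dihydro-2H-pyridine carrying a diazo(naphthyl)acetyl group at C4.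

Key step: step 16

Remark: the given structure fixes only C1 and C3; rotation about the hindered C5–C1′ biaryl bond should be slow, so step 16 is expected to give both atropo-diastereomers of the (1R,3R) compound, to be separated by chromatography at 32 or 33.

**Route**

Step 1
Reactants: 1 tert-butyl (2R)-2-methyl-4-oxopiperidine-1-carboxylate (commercial, enantiopure)
Product: 2 tert-butyl (7R)-7-methyl-1,4-dioxa-8-azaspiro[4.5]decane-8-carboxylate
Conditions: HOCH2CH2OH, PPTS (cat.), benzene, reflux, Dean–Stark
Reagents that add atoms: ethylene glycol, OCCO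
Why: Acid-catalysed ketalization with azeotropic removal of water should mask the ketone against the organolithium of the next step, PPTS being too weak an acid to cleave the Boc group, and the existing stereocentre is not involved.

Step 2
Reactants: 2 tert-butyl (7R)-7-methyl-1,4-dioxa-8-azaspiro[4.5]decane-8-carboxylate
Product: 4 tert-butyl (7R,9R)-7,9-dimethyl-1,4-dioxa-8-azaspiro[4.5]decane-8-carboxylate, via α-lithiated carbamate 3 (not isolated)
Conditions: s-BuLi, TMEDA, Et2O, −78 °C; then Me2SO4, −78 °C to rt
Reagents that add atoms: dimethyl sulfate, COS(=O)(=O)OC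
Why: Carbamate-directed α-lithiation–substitution of an N-Boc piperidine: A(1,3) strain with the Boc group holds the C7 methyl axial, s-BuLi/TMEDA removes the equatorial hydrogen at the unsubstituted α-carbon C9, and methylation with retention should place the new methyl trans to the old one, which sets the (9R) centre and the C2-symmetric array (cuprate addition to an N-acyl dihydropyridone is avoided because it is reported to favour the cis, meso-type arrangement).

Step 3
Reactants: 4 tert-butyl (7R,9R)-7,9-dimethyl-1,4-dioxa-8-azaspiro[4.5]decane-8-carboxylate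
Product: 5 tert-butyl (2R,6R)-2,6-dimethyl-4-oxopiperidine-1-carboxylate
Conditions: p-TsOH·H2O (cat.), acetone/H2O, 50 °C
Reagents that add atoms: water, O
Why: Mild aqueous acid hydrolysis of the dioxolane should release the ketone while the Boc group survives, and because nitrogen stays acylated the β-amino ketone cannot epimerize by retro-Michael opening, so the trans relationship is kept.

Step 4
Reactants: 5 tert-butyl (2R,6R)-2,6-dimethyl-4-oxopiperidine-1-carboxylate
Product: 7 tert-butyl (2R,6R)-2,6-dimethyl-4-(trifluoromethylsulfonyloxy)-3,6-dihydro-2H-pyridine-1-carboxylate, via lithium enolate 6 (not isolated)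
Conditions: LiN(SiMe3)2, THF, −78 °C; then PhNTf2, −78 to 0 °C; aq. NH4Cl
Reagents that add atoms: N-phenylbis(trifluoromethanesulfonimide), O=S(=O)(N(c1ccccc1)S(=O)(=O)C(F)(F)F)C(F)(F)F
Why: Kinetic enolate formation and O-sulfonylation (enol triflate synthesis); the C2 axis of ketone 5 makes both α-methylene groups equivalent, so a single alkenyl triflate should result and no stereocentre is touched.

Step 5
Reactants: 7 tert-butyl (2R,6R)-2,6-dimethyl-4-(trifluoromethylsulfonyloxy)-3,6-dihydro-2H-pyridine-1-carboxylate
Product: 8 tert-butyl (2R,6R)-4-[methoxy(methyl)carbamoyl]-2,6-dimethyl-3,6-dihydro-2H-pyridine-1-carboxylate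
Conditions: CO (1 atm), MeNH(OMe)·HCl, Pd(OAc)2 (3 mol %), Xantphos (3 mol %), Et3N, toluene, 60 °C
Reagents that add atoms: carbon monoxide, [C-]#[O+]; N,O-dimethylhydroxylamine hydrochloride, CNOC.Cl
Why: Palladium-catalysed aminocarbonylation of an alkenyl triflate: oxidative addition to zerovalent palladium, CO insertion and aminolysis of the acylpalladium by the hydroxylamine should give the Weinreb amide directly.

Step 6
Reactants: 9 2-methoxy-4-methylbenzoic acid
Product: 11 N,N-diethyl-2-methoxy-4-methylbenzamide, via 2-methoxy-4-methylbenzoyl chloride 10 (not isolated)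
Conditions: (COCl)2, DMF (cat.), CH2Cl2, 0 °C to rt; then Et2NH, Et3N, CH2Cl2, 0 °C
Reagents that add atoms: diethylamine, CCNCC
Why: Conversion of the acid to its chloride and amidation should install the tertiary amide that serves first as the directing group for ortho-metalation and later as the acyl acceptor in the annulation.

Step 7
Reactants: 11 N,N-diethyl-2-methoxy-4-methylbenzamide
Product: 14 N,N-diethyl-2-methoxy-4-methyl-6-(prop-2-en-1-yl)benzamide, via ortho-lithiated amide 12 (not isolated), via arylmagnesium bromide 13 (not isolated)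
Conditions: s-BuLi, TMEDA, THF, −78 °C; MgBr2·OEt2, −78 to 0 °C; then allyl bromide, 0 °C to rt
Reagents that add atoms: allyl bromide, C=CCBr
Why: Directed ortho-metalation: the diethylamide outranks the methoxy group as director and C6 is its only free ortho position, and transmetalation to magnesium should allow clean SN2 allylation without attack on the amide.

Step 8
Reactants: 14 N,N-diethyl-2-methoxy-4-methyl-6-(prop-2-en-1-yl)benzamide
Product: 16 8-methoxy-6-methylnaphthalen-1-ol, via benzylic allylic organolithium 15 (not isolated)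
Conditions: LiN(i-Pr)2 (2.5 equiv), THF, −78 °C to rt; then aq. HCl
Reagents that add atoms: none
Why: Anionic ring annulation of an o-allylbenzamide: deprotonation at the doubly activated benzylic–allylic CH2, attack of the allyl terminus on the amide carbonyl (six-membered ring), loss of diethylamide and tautomerization to the naphtholate, with aromatization as the driving force.

Step 9
Reactants: 16 8-methoxy-6-methylnaphthalen-1-ol
Product: 17 4-bromo-8-methoxy-6-methylnaphthalen-1-ol
Conditions: NBS (1.0 equiv), MeCN, −20 to 0 °C, dark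
Reagents that add atoms: N-bromosuccinimide, O=C1CCC(=O)N1Br
Why: Electrophilic aromatic bromination: the free hydroxyl is the strongest donor and directs NBS to its unhindered para position C4, whereas the corresponding position of the methoxy-bearing ring is flanked by the methyl group and activated only by an ether.

Step 10
Reactants: 17 4-bromo-8-methoxy-6-methylnaphthalen-1-ol
Product: 18 1-bromo-4,5-dimethoxy-7-methylnaphthalene
Conditions: MeI, K2CO3, DMF, rt
Reagents that add atoms: iodomethane, CI
Why: Williamson ether synthesis on the naphtholate should give the dimethyl ether, no other nucleophilic site being present.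

Step 11
Reactants: 18 1-bromo-4,5-dimethoxy-7-methylnaphthalene
Product: 20 (4,5-dimethoxy-7-methylnaphthalen-1-yl)methanol, via naphthyllithium 19 (not isolated)
Conditions: n-BuLi, THF, −78 °C; then (CH2O)n, −78 °C to rt; H2O
Reagents that add atoms: paraformaldehyde (as formaldehyde), C=O
Why: Bromine–lithium exchange is faster than any deprotonation at −78 °C, and the aryllithium should add to the formaldehyde released from paraformaldehyde to give the benzylic alcohol.

Step 12
Reactants: 20 (4,5-dimethoxy-7-methylnaphthalen-1-yl)methanol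
Product: 21 1-(chloromethyl)-4,5-dimethoxy-7-methylnaphthalene
Conditions: SOCl2, pyridine, CH2Cl2, −10 to 0 °C; used at once
Reagents that add atoms: thionyl chloride, O=S(Cl)Cl
Why: Chlorodehydroxylation of an activated benzylic alcohol in the presence of base, which should suppress acid-promoted self-alkylation of the electron-rich ring.

Step 13
Reactants: 21 1-(chloromethyl)-4,5-dimethoxy-7-methylnaphthalene; 8 tert-butyl (2R,6R)-4-[methoxy(methyl)carbamoyl]-2,6-dimethyl-3,6-dihydro-2H-pyridine-1-carboxylate
Product: 23 tert-butyl (2R,6R)-4-[2-(4,5-dimethoxy-7-methylnaphthalen-1-yl)acetyl]-2,6-dimethyl-3,6-dihydro-2H-pyridine-1-carboxylate, via benzylic Grignard reagent 22 (not isolated)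
Conditions: Mg (I2-activated), THF, 0 °C, slow addition of 21; then 8, THF, −20 to 0 °C; aq. NH4Cl
Reagents that add atoms: none
Why: Weinreb ketone synthesis: the benzylic Grignard reagent should add once to the N-methoxy-N-methylamide, which enforces mono-addition, so neither a tertiary alcohol nor a conjugate adduct is expected and the Boc group is untouched at this temperature.

Step 14
Reactants: 23 tert-butyl (2R,6R)-4-[2-(4,5-dimethoxy-7-methylnaphthalen-1-yl)acetyl]-2,6-dimethyl-3,6-dihydro-2H-pyridine-1-carboxylate
Product: 24 tert-butyl (2R,6R)-4-[2-diazo-2-(4,5-dimethoxy-7-methylnaphthalen-1-yl)acetyl]-2,6-dimethyl-3,6-dihydro-2H-pyridine-1-carboxylate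
Conditions: p-ABSA, DBU, MeCN, 0 °C to rt, dark
Reagents that add atoms: 4-acetamidobenzenesulfonyl azide, CC(=O)Nc1ccc(cc1)S(=O)(=O)N=[N+]=[N-]
Why: Regitz diazo transfer: the methylene flanked by the naphthyl ring and the ketone is acidic enough for DBU, and its enolate should take up the terminal nitrogen atoms of the sulfonyl azide to give the α-aryl-α-diazo ketone without prior formyl activation.

Step 15
Reactants: 25 chloroacetaldehyde dimethyl acetal
Product: 27 methoxyacetylene, via sodium methoxyacetylide 26 (not isolated)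
Conditions: NaNH2 (3 equiv), liq. NH3, −33 °C; evaporate NH3; then cold aq. NaCl, distil (bp 23 °C) into cold ClCH2CH2Cl
Reagents that add atoms: none
Why: Two successive base-induced eliminations (HCl, then methanol) and deprotonation of the alkyne by NaNH2 should give the sodium acetylide, which aqueous work-up protonates to the volatile ynol ether.

Step 16
Reactants: 24 tert-butyl (2R,6R)-4-[2-diazo-2-(4,5-dimethoxy-7-methylnaphthalen-1-yl)acetyl]-2,6-dimethyl-3,6-dihydro-2H-pyridine-1-carboxylate; 27 methoxyacetylene
Product: 32 tert-butyl (1R,3R)-5-(4,5-dimethoxy-7-methylnaphthalen-1-yl)-8-hydroxy-6-methoxy-1,3-dimethyl-3,4-dihydroisoquinoline-2(1H)-carboxylate, via aryl(alkenyl)ketene 28 (not isolated), via 4-alkenylcyclobutenone 29 (not isolated), via dienylketene 30 (not isolated), via cyclohexa-2,4-dienone 31 (not isolated)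
Conditions: hν (450 nm LEDs), 27 (5 equiv), ClCH2CH2Cl (0.05 M), 25 °C, sealed tube; then 80 °C
Reagents that add atoms: none
Why: Light absorbed by the diazo ketone expels N2 and the alkenyl group shifts from the carbonyl carbon to the carbene carbon (photochemical Wolff rearrangement) to give ketene 28; the nucleophilic CH carbon of methoxyacetylene attacks the ketene carbonyl carbon in a [2+2] cycloaddition to cyclobutenone 29, which opens (4π) to dienylketene 30, closes (6π) to dienone 31 and enolizes to phenol 32. The sequence is the Danheiser benzannulation in its diazo ketone variant, and the behaviour of a fully substituted ketene is modelled by the Smith–Hoehn reaction of diarylketenes with alkoxyacetylenes. The single new ring (C4a, C5, C6, C7, C8, C8a) closes by a thermally allowed disrotatory 6π-electrocyclization that joins the ketene carbon C8 to the former alkene CH, C8a. No stereocentre is created: C1 and C3 come unchanged from 24, and the sp3 centres that appear in 29 and 31 are erased again. Two selectivities are needed: the regiochemistry of the [2+2], which the polarity of the ynol ether secures (OMe next to the naphthyl-bearing C5, H next to C8–OH), and closure of 30 onto the ring alkene instead of the C1–C2 bond of the naphthalene, which should win because it costs no aromaticity and because 29 and 30 interconvert, so the isomer with the naphthyl group turned inward can return and re-open. Light of 450 nm excites the aryl diazo ketone but not the naphthalene or the phenolic product, and excess alkyne should outrun ketene dimerization.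

Step 17
Reactants: 32 tert-butyl (1R,3R)-5-(4,5-dimethoxy-7-methylnaphthalen-1-yl)-8-hydroxy-6-methoxy-1,3-dimethyl-3,4-dihydroisoquinoline-2(1H)-carboxylate
Product: 33 Ancistrocongoline B, (1R,3R)-5-(4,5-dimethoxy-7-methylnaphthalen-1-yl)-6-methoxy-1,2,3-trimethyl-1,2,3,4-tetrahydroisoquinolin-8-ol
Conditions: LiAlH4 (excess), THF, reflux; then H2O, aq. NaOH, extraction at about pH 9
Reagents that add atoms: none
Why: LiAlH4 reduction of a carbamate to an N-methyl amine (hydride addition, loss of tert-butoxide, reduction of the resulting iminium level); the phenol is only deprotonated, the aryl ethers are inert, and C1 and C3 carry no acidifying group, so their configuration is kept.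

**Compound list**

1 | tert-butyl (2R)-2-methyl-4-oxopiperidine-1-carboxylate | C[C@@H]1CC(=O)CCN1C(=O)OC(C)(C)C | starting material
2 | tert-butyl (7R)-7-methyl-1,4-dioxa-8-azaspiro[4.5]decane-8-carboxylate | C[C@@H]1CC2(CCN1C(=O)OC(C)(C)C)OCCO2 | intermediate
3 | tert-butyl (7R)-9-lithio-7-methyl-1,4-dioxa-8-azaspiro[4.5]decane-8-carboxylate (C–Li equatorial, trans to the methyl) | [Li][C@@H]1CC2(C[C@@H](C)N1C(=O)OC(C)(C)C)OCCO2 | intermediate (not isolated)
4 | tert-butyl (7R,9R)-7,9-dimethyl-1,4-dioxa-8-azaspiro[4.5]decane-8-carboxylate | C[C@@H]1CC2(C[C@@H](C)N1C(=O)OC(C)(C)C)OCCO2 | intermediate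
5 | tert-butyl (2R,6R)-2,6-dimethyl-4-oxopiperidine-1-carboxylate | C[C@@H]1CC(=O)C[C@@H](C)N1C(=O)OC(C)(C)C | intermediate
6 | lithium (2R,6R)-1-(tert-butoxycarbonyl)-2,6-dimethyl-1,2,3,6-tetrahydropyridin-4-olate | C[C@@H]1CC(O[Li])=C[C@@H](C)N1C(=O)OC(C)(C)C | intermediate (not isolated)
7 | tert-butyl (2R,6R)-2,6-dimethyl-4-(trifluoromethylsulfonyloxy)-3,6-dihydro-2H-pyridine-1-carboxylate | C[C@@H]1CC(OS(=O)(=O)C(F)(F)F)=C[C@@H](C)N1C(=O)OC(C)(C)C | intermediate
8 | tert-butyl (2R,6R)-4-[methoxy(methyl)carbamoyl]-2,6-dimethyl-3,6-dihydro-2H-pyridine-1-carboxylate | C[C@@H]1CC(C(=O)N(C)OC)=C[C@@H](C)N1C(=O)OC(C)(C)C | intermediate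
9 | 2-methoxy-4-methylbenzoic acid | COc1cc(C)ccc1C(=O)O | starting material
10 | 2-methoxy-4-methylbenzoyl chloride | COc1cc(C)ccc1C(=O)Cl | intermediate (not isolated)
11 | N,N-diethyl-2-methoxy-4-methylbenzamide | CCN(CC)C(=O)c1ccc(C)cc1OC | intermediate
12 | [2-(diethylcarbamoyl)-3-methoxy-5-methylphenyl]lithium | CCN(CC)C(=O)c1c([Li])cc(C)cc1OC | intermediate (not isolated)
13 | [2-(diethylcarbamoyl)-3-methoxy-5-methylphenyl]magnesium bromide | CCN(CC)C(=O)c1c([Mg]Br)cc(C)cc1OC | intermediate (not isolated)
14 | N,N-diethyl-2-methoxy-4-methyl-6-(prop-2-en-1-yl)benzamide | CCN(CC)C(=O)c1c(CC=C)cc(C)cc1OC | intermediate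
15 | {1-[2-(diethylcarbamoyl)-3-methoxy-5-methylphenyl]prop-2-en-1-yl}lithium | CCN(CC)C(=O)c1c(C([Li])C=C)cc(C)cc1OC | intermediate (not isolated)
16 | 8-methoxy-6-methylnaphthalen-1-ol | COc1cc(C)cc2cccc(O)c12 | intermediate
17 | 4-bromo-8-methoxy-6-methylnaphthalen-1-ol | COc1cc(C)cc2c(Br)ccc(O)c12 | intermediate
18 | 1-bromo-4,5-dimethoxy-7-methylnaphthalene | COc1ccc(Br)c2cc(C)cc(OC)c12 | intermediate
19 | (4,5-dimethoxy-7-methylnaphthalen-1-yl)lithium | COc1ccc([Li])c2cc(C)cc(OC)c12 | intermediate (not isolated)
20 | (4,5-dimethoxy-7-methylnaphthalen-1-yl)methanol | COc1ccc(CO)c2cc(C)cc(OC)c12 | intermediate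
21 | 1-(chloromethyl)-4,5-dimethoxy-7-methylnaphthalene | COc1ccc(CCl)c2cc(C)cc(OC)c12 | intermediate
22 | [(4,5-dimethoxy-7-methylnaphthalen-1-yl)methyl]magnesium chloride | COc1ccc(C[Mg]Cl)c2cc(C)cc(OC)c12 | intermediate (not isolated)
23 | tert-butyl (2R,6R)-4-[2-(4,5-dimethoxy-7-methylnaphthalen-1-yl)acetyl]-2,6-dimethyl-3,6-dihydro-2H-pyridine-1-carboxylate | C[C@@H]1CC(C(=O)Cc2ccc(OC)c3c(OC)cc(C)cc23)=C[C@@H](C)N1C(=O)OC(C)(C)C | intermediate
24 | tert-butyl (2R,6R)-4-[2-diazo-2-(4,5-dimethoxy-7-methylnaphthalen-1-yl)acetyl]-2,6-dimethyl-3,6-dihydro-2H-pyridine-1-carboxylate | C[C@@H]1CC(C(=O)C(=[N+]=[N-])c2ccc(OC)c3c(OC)cc(C)cc23)=C[C@@H](C)N1C(=O)OC(C)(C)C | intermediate (precursor of the key step)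
25 | chloroacetaldehyde dimethyl acetal (2-chloro-1,1-dimethoxyethane) | COC(CCl)OC | starting material
26 | sodium methoxyacetylide | [Na+].[C-]#COC | intermediate (not isolated)
27 | methoxyacetylene (methoxyethyne) | COC#C | intermediate
28 | tert-butyl (2R,6R)-4-[1-(4,5-dimethoxy-7-methylnaphthalen-1-yl)-2-oxoethenyl]-2,6-dimethyl-3,6-dihydro-2H-pyridine-1-carboxylate | C[C@@H]1CC(C(=C=O)c2ccc(OC)c3c(OC)cc(C)cc23)=C[C@@H](C)N1C(=O)OC(C)(C)C | intermediate (not isolated)
29 | tert-butyl (2R,6R)-4-[1-(4,5-dimethoxy-7-methylnaphthalen-1-yl)-2-methoxy-4-oxocyclobut-2-en-1-yl]-2,6-dimethyl-3,6-dihydro-2H-pyridine-1-carboxylate (both epimers at the ring carbon) | C[C@@H]1CC(C2(c3ccc(OC)c4c(OC)cc(C)cc34)C(OC)=CC2=O)=C[C@@H](C)N1C(=O)OC(C)(C)C | intermediate (not isolated)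
30 | tert-butyl (2R,6R)-4-[(1Z)-1-(4,5-dimethoxy-7-methylnaphthalen-1-yl)-2-methoxy-4-oxobuta-1,3-dien-1-yl]-2,6-dimethyl-3,6-dihydro-2H-pyridine-1-carboxylate | C[C@@H]1CC(/C(c2ccc(OC)c3c(OC)cc(C)cc23)=C(/OC)C=C=O)=C[C@@H](C)N1C(=O)OC(C)(C)C | intermediate (not isolated)
31 | tert-butyl (1R,3R)-5-(4,5-dimethoxy-7-methylnaphthalen-1-yl)-6-methoxy-1,3-dimethyl-8-oxo-3,4,8,8a-tetrahydroisoquinoline-2(1H)-carboxylate (C8a unassigned) | C[C@@H]1CC2=C(c3ccc(OC)c4c(OC)cc(C)cc34)C(OC)=CC(=O)C2[C@@H](C)N1C(=O)OC(C)(C)C | intermediate (not isolated)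
32 | tert-butyl (1R,3R)-5-(4,5-dimethoxy-7-methylnaphthalen-1-yl)-8-hydroxy-6-methoxy-1,3-dimethyl-3,4-dihydroisoquinoline-2(1H)-carboxylate | COc1cc(O)c2c(c1-c1ccc(OC)c3c(OC)cc(C)cc13)C[C@@H](C)N(C(=O)OC(C)(C)C)[C@@H]2C | intermediate (product of the key step)
33 | Ancistrocongoline B, (1R,3R)-5-(4,5-dimethoxy-7-methylnaphthalen-1-yl)-6-methoxy-1,2,3-trimethyl-1,2,3,4-tetrahydroisoquinolin-8-ol | COc1cc(O)c2c(c1-c1ccc(OC)c3c(OC)cc(C)cc13)C[C@@H](C)N(C)[C@@H]2C | target

**Count and risks**

Total step count: 17. Longest linear sequence: 11 steps (from 9 through steps 6–14, 16 and 17); the piperidine branch from 1 needs 9 steps.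

Steps most likely to fail:

1. Step 16. The dienylketene may close onto the C1–C2 bond of the naphthalene instead of the ring alkene, or the hindered, fully substituted ketene may be lost to dimerization or to acylation of the phenol already formed before it meets the alkyne. Fallback: take the naphthyl group out of the ketene and attach it afterwards by cross-coupling. The fallback sets out from Weinreb amide 8 and bromide 18 and returns at 32.
   - MeMgBr in THF should convert 8 into the methyl ketone F1.
   - Trifluoroacetylation of its kinetic enolate (LiN(SiMe3)2, CF3CO2CH2CF3) should give the trifluoroacetyl diketone F2.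
   - Deacylative diazo transfer (MsN3, Et3N, H2O, MeCN) should then give the diazomethyl ketone F3.
   - Irradiation of F3 with 27 is the standard benzannulation of a monosubstituted vinylketene, in which only the alkene can close, and should give the naphthyl-free phenol F4.
   - NBS should brominate F4 para to the hydroxyl to give the 5-bromo phenol F5.
   - Bromide 18, by way of 19, B(OMe)3 and aqueous acid, should give the naphthylboronic acid F6.
   - Suzuki–Miyaura coupling of F5 with F6 (Pd(OAc)2, SPhos, K3PO4, toluene/H2O, 90 °C) should form the C5–C1′ bond and give 32.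

2. Step 2. In the conformer needed for equatorial lithiation the axial C7 methyl group and the axial ketal oxygen clash, so deprotonation may be slow or the trans preference eroded. Fallback: carry C4 through the lithiation as an sp2 carbon without an axial substituent. The fallback sets out from 1 and returns at 5.
   - Wittig methylenation (Ph3P=CH2, THF) should give the 4-methylidene carbamate F7.
   - The same carbamate-directed lithiation and methylation (s-BuLi, TMEDA, Et2O, −78 °C; Me2SO4) should give the trans-dimethyl methylidene carbamate F8.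
   - Ozonolysis (O3, CH2Cl2/MeOH, −78 °C; Me2S) should unveil ketone 5.

3. Step 13. During magnesium insertion the electron-rich benzylic chloride may dimerize in a Wurtz-type coupling, or the Grignard reagent may react through its ring ortho position. Fallback: avoid any benzylic organometallic and form the bond by Nozaki–Hiyama–Kishi coupling. The fallback sets out from bromide 18 and triflate 7 and returns at 23.
   - Bromine–lithium exchange (by way of 19) and opening of ethylene oxide should give the naphthylethanol F9.
   - Dess–Martin oxidation should give the naphthylacetaldehyde F10.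
   - Coupling of 7 with F10 (CrCl2, NiCl2 cat., DMF, rt) should give the allylic alcohol F11 as a mixture of carbinol epimers.
   - Dess–Martin oxidation of F11 should give ketone 23.

**Further compounds**

F1 | step 16 | tert-butyl (2R,6R)-4-acetyl-2,6-dimethyl-3,6-dihydro-2H-pyridine-1-carboxylate | C[C@@H]1CC(C(C)=O)=C[C@@H](C)N1C(=O)OC(C)(C)C
F2 | step 16 | tert-butyl (2R,6R)-2,6-dimethyl-4-(4,4,4-trifluoro-3-oxobutanoyl)-3,6-dihydro-2H-pyridine-1-carboxylate | C[C@@H]1CC(C(=O)CC(=O)C(F)(F)F)=C[C@@H](C)N1C(=O)OC(C)(C)C
F3 | step 16 | tert-butyl (2R,6R)-4-(2-diazoacetyl)-2,6-dimethyl-3,6-dihydro-2H-pyridine-1-carboxylate | C[C@@H]1CC(C(=O)C=[N+]=[N-])=C[C@@H](C)N1C(=O)OC(C)(C)C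
F4 | step 16 | tert-butyl (1R,3R)-8-hydroxy-6-methoxy-1,3-dimethyl-3,4-dihydroisoquinoline-2(1H)-carboxylate | COc1cc(O)c2c(c1)C[C@@H](C)N(C(=O)OC(C)(C)C)[C@@H]2C
F5 | step 16 | tert-butyl (1R,3R)-5-bromo-8-hydroxy-6-methoxy-1,3-dimethyl-3,4-dihydroisoquinoline-2(1H)-carboxylate | COc1cc(O)c2c(c1Br)C[C@@H](C)N(C(=O)OC(C)(C)C)[C@@H]2C
F6 | step 16 | (4,5-dimethoxy-7-methylnaphthalen-1-yl)boronic acid | COc1ccc(B(O)O)c2cc(C)cc(OC)c12
F7 | step 2 | tert-butyl (2R)-2-methyl-4-methylidenepiperidine-1-carboxylate | C[C@@H]1CC(=C)CCN1C(=O)OC(C)(C)C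
F8 | step 2 | tert-butyl (2R,6R)-2,6-dimethyl-4-methylidenepiperidine-1-carboxylate | C[C@@H]1CC(=C)C[C@@H](C)N1C(=O)OC(C)(C)C
F9 | step 13 | 2-(4,5-dimethoxy-7-methylnaphthalen-1-yl)ethan-1-ol | OCCc1ccc(OC)c2c(OC)cc(C)cc12
F10 | step 13 | 2-(4,5-dimethoxy-7-methylnaphthalen-1-yl)acetaldehyde | O=CCc1ccc(OC)c2c(OC)cc(C)cc12
F11 | step 13 | tert-butyl (2R,6R)-4-[2-(4,5-dimethoxy-7-methylnaphthalen-1-yl)-1-hydroxyethyl]-2,6-dimethyl-3,6-dihydro-2H-pyridine-1-carboxylate | C[C@@H]1CC(C(O)Cc2ccc(OC)c3c(OC)cc(C)cc23)=C[C@@H](C)N1C(=O)OC(C)(C)C
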